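## Retrosynthetic overview

1. The oxirane is formed last, by face- and site-selective oxygen transfer to the Δ3 olefin of a macrocyclic 1,3-diene of the cembrene-C type.
2. The diene comes from a C2 carbinol (syn-dehydration) and an isopropenyl group (hydrogenation), both left behind by the ring closure.
3. The fourteen-membered ring is formed first, through the C1–C2 bond: the prenyl terminus attacks a Lewis-acid-activated C2 enal (cation–olefin/carbonyl-ene closure) in a seco-chain that already carries both esters and both acetates, so the two enoate olefins cannot compete.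
4. The seco-enal is cut at C7=C8 (Z-selective Still–Gennari union) into a west dialdehyde (C2–C7) and an east phosphonate (C8–C15).
5. West: asymmetric vinylogous Mukaiyama aldol of the prenal dienol ether with glyoxal mono-acetal. East: ynoate hydroalumination–aldol, lipase resolution, phosphonoacetate alkylation.

Locants are cembrane locants: C1 carries the isopropyl group, the ring runs C2, C3/C4 (oxirane), C6 (OAc), C7=C8 (C19 ester), C11=C12 (C20 ester), C13 (OAc), C14.

Assumption 1: the (S)-tryptophan-derived oxazaborolidinone directs the dienol ether to the Re face of aldehyde 3; if the sense is opposite, the catalyst from (R)-tryptophan is used.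

Assumption 2: the ene closure gives the 1,2-trans adduct (both chain ends pseudo-equatorial in a chair-like transition state) as two diastereomers that differ only in the absolute sense of the C1/C2 pair; both are carried on and converge in step 13.

## Route

Step 1
Reactants: 1 3-methylbut-2-enal (prenal)
Product: 2 (E)-tert-butyl(dimethyl)[(3-methylbuta-1,3-dien-1-yl)oxy]silane
Conditions: TBSOTf, Et3N, CH2Cl2, 0 °C to rt
Reagents that add atoms: tert-butyldimethylsilyl trifluoromethanesulfonate, CC(C)(C)[Si](C)(C)OS(=O)(=O)C(F)(F)F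
Why: O-silylation of the enal with γ-deprotonation (silyl dienol ether formation) gives the E-dienol ether that serves as the C2–C5/C18 nucleophile.

Step 2
Reactants: 2 (E)-silyl dienol ether; 3 2,2-dimethoxyacetaldehyde (anhydrous, freshly distilled)
Product: 4 (2E,5R)-5-hydroxy-6,6-dimethoxy-3-methylhex-2-enal
Conditions: (S)-4-(indol-3-ylmethyl)-2-phenyl-3-tosyl-1,3,2-oxazaborolidin-5-one (0.5 equiv), i-PrOH, EtCN, −78 °C
Reagents that add atoms: none
Why: Asymmetric vinylogous Mukaiyama aldol addition, in which the boron-bound aldehyde is attacked at its Re face by the γ-carbon of the dienol ether (the indole ring blocks the other face), sets C6 as R and gives the E-enal directly, while propan-2-ol takes up the silyl group and turns the catalyst over.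

Step 3
Reactants: 4 (2E,5R)-5-hydroxy-6,6-dimethoxy-3-methylhex-2-enal
Product: 5 (2R,4E)-1,1-dimethoxy-4-methyl-6-oxohex-4-en-2-yl acetate
Conditions: Ac2O, pyridine, 4-(dimethylamino)pyridine (cat.), CH2Cl2, 0 °C
Reagents that add atoms: acetic anhydride, CC(=O)OC(C)=O
Why: Nucleophile-catalysed acetylation of the secondary alcohol installs the C6 acetate without touching the stereocenter or the enal.

Step 4
Reactants: 5 (2R,4E)-1,1-dimethoxy-4-methyl-6-oxohex-4-en-2-yl acetate
Product: 6 (2R,4E)-4-methyl-1,6-dioxohex-4-en-2-yl acetate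
Conditions: CF3CO2H–H2O (4:1), CHCl3, 0 °C; used crude
Reagents that add atoms: water, O
Why: Acid-catalysed acetal hydrolysis unmasks the α-acetoxy aldehyde (C7) under conditions that leave the acetate and the thermodynamically preferred E-enal unchanged, C6 being configurationally stable in acid.

Step 5
Reactants: 7 4-bromobut-1-yne
Product: 9 methyl 5-bromopent-2-ynoate, via lithium acetylide 8 (not isolated)
Conditions: LiN(i-Pr)2, THF, −78 °C; ClCO2Me, −78 to 0 °C
Reagents that add atoms: methyl chloroformate, COC(=O)Cl
Why: Deprotonation of the terminal alkyne and C-acylation of the acetylide gives the ynoate that holds C9–C12 and the C20 ester, the primary bromide being inert at −78 °C.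

Step 6
Reactants: 10 4-methylpent-3-en-1-ol
Product: 11 4-methylpent-3-enal
Conditions: Dess–Martin periodinane, pyridine, CH2Cl2, 0 °C; used at once as a dried solution
Reagents that add atoms: none
Why: Buffered Dess–Martin oxidation gives the β,γ-unsaturated aldehyde without migration of the double bond into conjugation.

Step 7
Reactants: 9 methyl 5-bromopent-2-ynoate; 11 4-methylpent-3-enal
Product: 13 methyl (2Z)-5-bromo-2-(1-hydroxy-4-methylpent-3-en-1-yl)pent-2-enoate (racemic), via vinylalane 12 (not isolated)
Conditions: i-Bu2AlH, OP(NMe2)3, THF, 0 °C; then 11, 0 °C to rt; aq. Rochelle salt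
Reagents that add atoms: none
Why: Conjugate hydroalumination of the ynoate gives the α-alumino acrylate (aluminium allenolate), which adds to the aldehyde at C12 from the side of H-11, so the Morita–Baylis–Hillman-type adduct has CO2Me cis to C10 (Z) and C13 is formed racemic.

Step 8
Reactants: 13 racemic methyl (2Z)-5-bromo-2-(1-hydroxy-4-methylpent-3-en-1-yl)pent-2-enoate
Product: 14 methyl (2Z)-2-[(1R)-1-acetoxy-4-methylpent-3-en-1-yl]-5-bromopent-2-enoate
Conditions: Burkholderia cepacia lipase (Amano PS, immobilized), vinyl acetate, t-BuOMe, 30 °C, stopped at 50% conversion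
Reagents that add atoms: vinyl acetate, CC(=O)OC=C
Why: Lipase-catalysed kinetic resolution by acyl transfer, which by the Kazlauskas rule (large group = ester-bearing alkenyl, medium group = CH2 chain) acetylates only the R alcohol, sets C13 and installs its acetate in one operation (50% maximum, the S alcohol is separated by chromatography).

Step 9
Reactants: 14 (R)-acetate bromide; 15 methyl 2-[bis(2,2,2-trifluoroethoxy)phosphoryl]acetate (1.5 equiv)
Product: 17 dimethyl (5Z)-6-[(1R)-1-acetoxy-4-methylpent-3-en-1-yl]-2-[bis(2,2,2-trifluoroethoxy)phosphoryl]hept-5-enedioate (C2 epimers), via sodium phosphonoenolate 16 (not isolated)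
Conditions: NaH, DMF, 0 °C; then 14, 0 to 40 °C
Reagents that add atoms: none
Why: SN2 C-alkylation of the soft, weakly basic phosphonoacetate anion at the primary bromide gives the α-substituted Still–Gennari reagent, the hindered trisubstituted enoate and its acetate being poor acceptors, and the new center at C8 is erased in the next step.

Step 10
Reactants: 17 east phosphonate; 6 west dialdehyde (1.0 equiv)
Product: 19 dimethyl (2Z,5Z)-2-[(2R,4E)-2-acetoxy-4-methyl-6-oxohex-4-en-1-ylidene]-6-[(1R)-1-acetoxy-4-methylpent-3-en-1-yl]hept-5-enedioate, via potassium phosphonate carbanion 18 (not isolated)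
Conditions: KN(SiMe3)2, 18-crown-6, THF, −78 °C; then 6, −78 °C
Reagents that add atoms: none
Why: Still–Gennari (Z-selective Horner–Wadsworth–Emmons) olefination, in which the dissociated potassium bis(trifluoroethyl)phosphonate adds irreversibly and eliminates fast, gives the C7=C8 enoate with CO2Me cis to C6 and reacts only with the far more electrophilic α-acetoxy aldehyde of 6 and not with its β,β-disubstituted enal, C6 being untouched at −78 °C.

Step 11
Reactants: 19 seco-enal
Product: 20 dimethyl (1S,2R,3E,6R,7Z,11Z,13R)-6,13-diacetoxy-2-hydroxycembra-3,7,11,15-tetraene-19,20-dioate (1,2-trans; formed together with its (1R,2S) 1,2-trans diastereomer)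
Conditions: Me2AlCl (5 equiv), CH2Cl2, −78 to −20 °C, 19 added by syringe pump to 0.002 M
Reagents that add atoms: none
Why: Proposed new method: the Me2AlCl-bound enal is the C2 electrophile (the flask equivalent of the ionized allylic diphosphate) and the prenyl C1=C15 olefin is the only π-nucleophile left, because Δ7 and Δ11 are electron-poor enoates and attack at the quaternary β-carbon is disfavoured, so C1 adds to the carbonyl carbon and a methyl hydrogen passes to oxygen in a six-membered transition state to give the fourteen-membered ring, the isopropenyl group and the C2 carbinol (C1 and C2 are formed 1,2-trans and erased later), the closest known reaction type being the Lewis-acid-promoted carbonyl-ene (Prins-type) cyclization of ω-isopropylidene aldehydes (citral to isopiperitenol, alkynal closures to 12–16-membered rings) and the SnCl4-induced acylium–olefin closure of polyprenoyl chlorides to cembrane rings.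

Step 12
Reactants: 20 ene adduct
Product: 21 dimethyl (1S,2S,3E,6R,7Z,11Z,13R)-6,13-diacetoxy-2-hydroxycembra-3,7,11-triene-19,20-dioate (1,2-trans; together with its (1R,2R) diastereomer)
Conditions: H2 (1 atm), RhCl(PPh3)3 (10 mol%), benzene, rt
Reagents that add atoms: none
Why: Homogeneous hydrogenation with RhCl(PPh3)3 reduces only the 1,1-disubstituted isopropenyl olefin, the trisubstituted Δ3 olefin and the two trisubstituted enoates being far slower (the carvone-to-carvotanacetone selectivity), so the isopropyl group is made without touching a stereocenter.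

Step 13
Reactants: 21 1,2-trans allylic alcohol
Product: 23 dimethyl (1E,3E,6R,7Z,11Z,13R)-6,13-diacetoxycembra-1,3,7,11-tetraene-19,20-dioate, via sulfamate ester 22 (not isolated)
Conditions: Burgess reagent (MeO2C–N(−)–SO2–N(+)Et3, 2.5 equiv), benzene, rt then 50 °C
Reagents that add atoms: none
Why: Burgess dehydration, a thermal syn (Ei) elimination of the C2 sulfamate with H-1 as the only β-hydrogen, converts either 1,2-trans diastereomer into the 1E olefin (C14 and C3 cis, isopropyl trans to C3) and so gives the conjugated diene of the cembrene-C type while erasing both new stereocenters.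

Step 14
Reactants: 23 macrocyclic 1,3-diene
Product: 24 dimethyl (1E,3S,4S,6R,7Z,11Z,13R)-6,13-diacetoxy-3,4-epoxycembra-1,7,11-triene-19,20-dioate (CNP0359666.2)
Conditions: 1,2:4,5-di-O-isopropylidene-β-L-erythro-2,3-hexodiulo-2,6-pyranose (L-fructose-derived Shi ketone, 30 mol%), 2KHSO5·KHSO4·K2SO4, K2CO3, Bu4NHSO4, MeCN–CH2(OMe)2–aq. Na2B4O7/Na2EDTA (pH 10.5), 0 °C
Reagents that add atoms: potassium peroxymonosulfate (KHSO5), [K+].[O-]S(=O)(=O)OO
Why: Shi asymmetric epoxidation, in which the chiral dioxirane transfers oxygen through a spiro transition state to the less hindered electron-rich Δ3 olefin (Δ1 is shielded by the isopropyl group, Δ7 and Δ11 are electron-poor enoates), sets C3 and C4 as S,S because this ketone is the mirror image of the D-fructose ketone that gives R,R-epoxides from E-olefins.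

## Compound list

1 | 3-methylbut-2-enal | CC(C)=CC=O | starting material
2 | (E)-tert-butyl(dimethyl)[(3-methylbuta-1,3-dien-1-yl)oxy]silane | C=C(C)/C=C/O[Si](C)(C)C(C)(C)C | intermediate
3 | 2,2-dimethoxyacetaldehyde | COC(OC)C=O | starting material
4 | (2E,5R)-5-hydroxy-6,6-dimethoxy-3-methylhex-2-enal | O=C/C=C(\C)C[C@@H](O)C(OC)OC | intermediate
5 | (2R,4E)-1,1-dimethoxy-4-methyl-6-oxohex-4-en-2-yl acetate | O=C/C=C(\C)C[C@@H](OC(C)=O)C(OC)OC | intermediate
6 | (2R,4E)-4-methyl-1,6-dioxohex-4-en-2-yl acetate | O=C/C=C(\C)C[C@@H](OC(C)=O)C=O | intermediate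
7 | 4-bromobut-1-yne | C#CCCBr | starting material
8 | lithium 4-bromobut-1-yn-1-ide | [Li+].[C-]#CCCBr | intermediate (not isolated)
9 | methyl 5-bromopent-2-ynoate | COC(=O)C#CCCBr | intermediate
10 | 4-methylpent-3-en-1-ol | CC(C)=CCCO | starting material
11 | 4-methylpent-3-enal | CC(C)=CCC=O | intermediate
12 | methyl (2E)-2-[bis(2-methylpropyl)alumanyl]-5-bromopent-2-enoate (in equilibrium with its aluminium allenolate) | BrCC/C=C(\C(=O)OC)[Al](CC(C)C)CC(C)C | intermediate (not isolated)
13 | methyl (2Z)-5-bromo-2-(1-hydroxy-4-methylpent-3-en-1-yl)pent-2-enoate, racemic | CC(C)=CCC(O)/C(C(=O)OC)=C/CCBr | intermediate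
14 | methyl (2Z)-2-[(1R)-1-acetoxy-4-methylpent-3-en-1-yl]-5-bromopent-2-enoate | CC(C)=CC[C@@H](OC(C)=O)/C(C(=O)OC)=C/CCBr | intermediate
15 | methyl 2-[bis(2,2,2-trifluoroethoxy)phosphoryl]acetate | COC(=O)CP(=O)(OCC(F)(F)F)OCC(F)(F)F | starting material
16 | sodium salt of 15 (phosphonoenolate) | [Na+].COC(=O)[CH-]P(=O)(OCC(F)(F)F)OCC(F)(F)F | intermediate (not isolated)
17 | dimethyl (5Z)-6-[(1R)-1-acetoxy-4-methylpent-3-en-1-yl]-2-[bis(2,2,2-trifluoroethoxy)phosphoryl]hept-5-enedioate (C2 epimers) | CC(C)=CC[C@@H](OC(C)=O)/C(C(=O)OC)=C/CCC(C(=O)OC)P(=O)(OCC(F)(F)F)OCC(F)(F)F | intermediate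
18 | potassium salt of 17 (phosphonate carbanion) | [K+].CC(C)=CC[C@@H](OC(C)=O)/C(C(=O)OC)=C/CC[C-](C(=O)OC)P(=O)(OCC(F)(F)F)OCC(F)(F)F | intermediate (not isolated)
19 | dimethyl (2Z,5Z)-2-[(2R,4E)-2-acetoxy-4-methyl-6-oxohex-4-en-1-ylidene]-6-[(1R)-1-acetoxy-4-methylpent-3-en-1-yl]hept-5-enedioate (seco-enal) | O=C/C=C(\C)C[C@@H](OC(C)=O)/C=C(\C(=O)OC)CC/C=C(\C(=O)OC)[C@H](OC(C)=O)CC=C(C)C | intermediate
20 | dimethyl (1S,2R,3E,6R,7Z,11Z,13R)-6,13-diacetoxy-2-hydroxycembra-3,7,11,15-tetraene-19,20-dioate (1,2-trans; the (1R,2S) 1,2-trans diastereomer accompanies it) | COC(=O)/C1=C\[C@H](OC(C)=O)C/C(C)=C/[C@@H](O)[C@H](C(C)=C)C[C@@H](OC(C)=O)/C(C(=O)OC)=C/CC1 | intermediate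
21 | dimethyl (1S,2S,3E,6R,7Z,11Z,13R)-6,13-diacetoxy-2-hydroxycembra-3,7,11-triene-19,20-dioate (1,2-trans; the (1R,2R) diastereomer accompanies it) | COC(=O)/C1=C\[C@H](OC(C)=O)C/C(C)=C/[C@@H](O)[C@H](C(C)C)C[C@@H](OC(C)=O)/C(C(=O)OC)=C/CC1 | intermediate
22 | triethylammonium salt of the C2 O-[N-(methoxycarbonyl)sulfamate] of 21 | COC(=O)/C1=C\[C@H](OC(C)=O)C/C(C)=C/[C@@H](OS(=O)(=O)[N-]C(=O)OC)[C@H](C(C)C)C[C@@H](OC(C)=O)/C(C(=O)OC)=C/CC1.CC[NH+](CC)CC | intermediate (not isolated)
23 | dimethyl (1E,3E,6R,7Z,11Z,13R)-6,13-diacetoxycembra-1,3,7,11-tetraene-19,20-dioate | COC(=O)/C1=C\[C@H](OC(C)=O)C/C(C)=C/C=C(/C(C)C)C[C@@H](OC(C)=O)/C(C(=O)OC)=C/CC1 | intermediate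
24 | dimethyl (1E,3S,4S,6R,7Z,11Z,13R)-6,13-diacetoxy-3,4-epoxycembra-1,7,11-triene-19,20-dioate | COC(=O)/C1=C\[C@H](OC(C)=O)C[C@]2(C)O[C@H]2/C=C(/C(C)C)C[C@@H](OC(C)=O)/C(C(=O)OC)=C/CC1 | target

## Step count and risks

Total steps: 14. Longest linear sequence: 9 steps (7 → 9 → 13 → 14 → 17 → 19 → 20 → 21 → 23 → 24; the west branch 1 → 2 → 4 → 5 → 6 → 19 is equally long).

Steps most likely to fail:

Step 11 (macrocyclic ene closure). The enal may be too weak an enophile at high dilution, or oligomerization and methyl transfer from aluminium may win.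

Step 13 (dehydration to the diene). The allylic sulfamate may ionize (1,4-elimination to the 2,4-diene or allylic transposition), or the ene adduct may prove to be 1,2-cis, which would give the wrong C1=C2 geometry. Fallback: the olefin is made from the ketone, independent of the C1/C2 configuration. It sets out from 21. Dess–Martin oxidation gives the enone F1. KN(SiMe3)2 and N-(5-chloropyridin-2-yl)bis(trifluoromethanesulfonyl)imide at −78 °C trap the cross-conjugated enolate (the bulkier isopropyl group cis to oxygen) as the dienyl triflate F2. Pd(OAc)2/PPh3/Bu3SnH/LiCl reduces the C–OTf bond with retention, and the sequence comes back to the route at 23.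

Step 14 (epoxidation of the diene). Oxygen may go to Δ1 as well as Δ3, or to both. Fallback: the order of olefin formation and oxygen transfer is reversed. It sets out from 21, where Δ3 is the only electron-rich olefin. The same L-fructose-derived ketone/KHSO5 system gives the 2-hydroxy-3,4-epoxide F3. Burgess syn-elimination of F3 (H-1 is the only β-hydrogen and no allyl cation can form next to the oxirane) gives the vinyl oxirane directly, and the sequence comes back to the route at 24.

Further compounds
F1 | step 13 | dimethyl (3E,6R,7Z,11Z,13R)-6,13-diacetoxy-2-oxocembra-3,7,11-triene-19,20-dioate (C1 epimers) | COC(=O)/C1=C\[C@H](OC(C)=O)C/C(C)=C/C(=O)C(C(C)C)C[C@@H](OC(C)=O)/C(C(=O)OC)=C/CC1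
F2 | step 13 | dimethyl (1Z,3E,6R,7Z,11Z,13R)-6,13-diacetoxy-2-(trifluoromethanesulfonyloxy)cembra-1,3,7,11-tetraene-19,20-dioate | COC(=O)/C1=C\[C@H](OC(C)=O)C/C(C)=C/C(OS(=O)(=O)C(F)(F)F)=C(/C(C)C)C[C@@H](OC(C)=O)/C(C(=O)OC)=C/CC1
F3 | step 14 | dimethyl (1S,2S,3S,4S,6R,7Z,11Z,13R)-6,13-diacetoxy-3,4-epoxy-2-hydroxycembra-7,11-diene-19,20-dioate (with its (1R,2R) diastereomer) | COC(=O)/C1=C\[C@H](OC(C)=O)C[C@]2(C)O[C@H]2[C@@H](O)[C@H](C(C)C)C[C@@H](OC(C)=O)/C(C(=O)OC)=C/CC1
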